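## Retrosynthetic overview

1. Last disconnection: the 4'-OH is released from its tosylate by S–O cleavage, so the ortho-prenylphenol exists only after all heating is over.
2. Key disconnection: ring C (the 4-pyranone) is cut at C4–C4a and O1–C2. This gives phloroglucinol and a ring B α-methoxy-β-keto ester that already holds C2, C3 (with 3-OMe) and C4.
3. Enabling feature: ring A bears oxygen on C5, C7 and C8a (O1) in a 1,3,5 pattern, so it is threefold-symmetric phloroglucinol. Whichever of its three identical C–H carbons is acylated becomes C4a, an adjacent OH becomes O1, and the other two OH groups are 5-OH and 7-OH, so ring A needs neither protection nor regiocontrol.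
4. Keto ester: the aroyl C–Cα bond comes from a crossed Claisen condensation of methyl methoxyacetate with tosylated methyl 5-prenylvanillate. The C5'–CH2 bond comes from an aromatic Claisen rearrangement of the 1,1-dimethylallyl ether of methyl vanillate, made via the dimethylpropargyl ether and semi-hydrogenation.
5. Ring order: rings A and B are bought as arenes, and ring C is the only ring formed (step 6).

Key step: step 6

Remark: the target has no stereocentre and its only alkene carries two identical methyl groups, so no configuration has to be controlled. Stereocentres in transient or enolisable intermediates are racemic and disappear.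

## Route

Step 1
Reactants: 1 methyl vanillate (methyl 4-hydroxy-3-methoxybenzoate); 2 3-chloro-3-methylbut-1-yne
Product: 3 methyl 3-methoxy-4-[(2-methylbut-3-yn-2-yl)oxy]benzoate
Conditions: 2 (1.3 equiv), DBU (1.4 equiv), CuCl2·2H2O (1 mol %), MeCN, 0 °C to rt
Reagents that add atoms: none
Why: Copper-catalysed propargylic O-alkylation, in which the copper acetylide of 2 ionises to a stabilised propargyl/allenylidene cation that the DBU-generated phenoxide captures at the tertiary carbon, a process that suits electron-poor phenols and leaves the methyl ester untouched.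

Step 2
Reactants: 3 methyl 3-methoxy-4-[(2-methylbut-3-yn-2-yl)oxy]benzoate
Product: 4 methyl 3-methoxy-4-[(2-methylbut-3-en-2-yl)oxy]benzoate
Conditions: H2 (1 atm, stopped after 1 equiv), Pd/CaCO3 poisoned with Pb(OAc)2, quinoline, EtOAc, rt
Reagents that add atoms: none
Why: Lindlar semi-hydrogenation, in which the poisoned palladium surface binds the terminal alkyne far more strongly than the monosubstituted alkene formed, so uptake should stop at 4 without touching the aryl ether C–O bond or the ester.

Step 3
Reactants: 4 methyl 3-methoxy-4-[(2-methylbut-3-en-2-yl)oxy]benzoate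
Product: 6 methyl 4-hydroxy-3-methoxy-5-(3-methylbut-2-en-1-yl)benzoate, via ortho-dienone 5 (not isolated)
Conditions: PhNEt2, 130–140 °C, Ar
Reagents that add atoms: none
Why: Aromatic Claisen rearrangement, whose [3,3] shift can end productively only at C5 (C3 carries OMe and the para carbon carries the ester), inverts the 1,1-dimethylallyl unit to a prenyl group in racemic dienone 5 and is completed by tautomerisation to 6, with the gem-dimethyl group lowering the temperature needed and the basic solvent suppressing acid-catalysed chroman closure.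

Step 4
Reactants: 6 methyl 4-hydroxy-3-methoxy-5-(3-methylbut-2-en-1-yl)benzoate
Product: 7 methyl 3-methoxy-5-(3-methylbut-2-en-1-yl)-4-(tosyloxy)benzoate
Conditions: TsCl (1.3 equiv), K2CO3 (2.5 equiv), acetone, reflux
Reagents that add atoms: p-toluenesulfonyl chloride, Cc1ccc(cc1)S(=O)(=O)Cl
Why: O-Sulfonylation of a phenoxide, in which K2CO3 deprotonates the acidic para-ester phenol and the phenoxide attacks the sulfur of TsCl despite its two ortho neighbours, under conditions inert to the alkene and the ester.

Step 5
Reactants: 7 methyl 3-methoxy-5-(3-methylbut-2-en-1-yl)-4-(tosyloxy)benzoate; 8 methyl methoxyacetate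
Product: 10 methyl 2-methoxy-3-[3-methoxy-5-(3-methylbut-2-en-1-yl)-4-(tosyloxy)phenyl]-3-oxopropanoate (racemic), via lithium enolate of methyl methoxyacetate 9 (not isolated)
Conditions: 8 (3.0 equiv), LiN(SiMe3)2 (3.2 equiv), THF, −78 °C; then 7, −78 to 0 °C; AcOH quench
Reagents that add atoms: none
Why: Crossed Claisen condensation, in which 7 has no α-hydrogen and a carbonyl made more electrophilic by the para sulfonate, so preformed chelated enolate 9 adds to it and deprotonation of the doubly activated C–H of 10 by surplus base pulls the equilibrium forward, while the low temperature spares the hindered aryl tosylate and the new α-carbon is racemic and enolisable without consequence.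

Step 6
Reactants: 10 methyl 2-methoxy-3-[3-methoxy-5-(3-methylbut-2-en-1-yl)-4-(tosyloxy)phenyl]-3-oxopropanoate; 11 phloroglucinol (benzene-1,3,5-triol)
Product: 15 4'-O-tosyl dodoviscin J [4-(5,7-dihydroxy-3-methoxy-4-oxo-4H-chromen-2-yl)-2-methoxy-6-(3-methylbut-2-en-1-yl)phenyl tosylate], via aroyl(methoxy)ketene 12 (not isolated), via acylphloroglucinol diketone 13 (not isolated), via cyclic hemiketal 14 (not isolated)
Conditions: 11 (anhydrous, 1.5 equiv), neat melt, N2 sweep to carry off MeOH and H2O, 235–240 °C (microwave or preheated metal bath), 10–20 min; H2O trituration, chromatography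
Reagents that add atoms: none
Why: Above roughly 200 °C the enol form of 10 expels methanol to give aroyl(methoxy)ketene 12, and one of the three identical, strongly nucleophilic C–H carbons of 11 attacks the ketene carbon, forging C4–C4a and, after rearomatisation, giving β-diketone 13. A hydroxyl ortho to the new acyl group then adds to the aryl ketone carbonyl (6-exo-trig closure of ring C, forming O1–C2) to give hemiketal 14, and loss of water across C2–C3 leaves the aromatic 4-pyranone of 15. The closest known reaction type is the Mentzer thermal pyrone synthesis from phenols and β-keto esters, which performs best with phloroglucinol and is established for α-alkoxy aroylacetates as an entry to 3-alkoxyflavones. No stereocentre survives, because the racemic α-carbon of 10 and both centres of 14 become sp2. The selectivity at stake is acylation (chromone) against hydroxyalkylation (4-arylcoumarin): without acid the conjugated, α-methoxy-flanked aryl ketone is too poor an electrophile for Pechmann-type attack by the arene whereas the ester carbon is activated as the ketene, all three ring A positions are the same so no regioisomer can arise, and the first acyl group deactivates ring A towards a second condensation. The 4'-tosylate tolerates neutral heat and withholds the free phenol that the ortho-prenyl group would need to close a chroman.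

Step 7
Reactants: 15 4'-O-tosyl dodoviscin J
Product: 16 dodoviscin J [5,7-dihydroxy-2-[4-hydroxy-3-methoxy-5-(3-methylbut-2-en-1-yl)phenyl]-3-methoxy-4H-chromen-4-one]
Conditions: KOH (10 equiv), MeOH–H2O (4:1), reflux, Ar; then cold 1 M HCl to pH 4–5
Reagents that add atoms: none
Why: Alkaline S–O cleavage of an aryl sulfonate, in which hydroxide attacks sulfur and expels the 4'-phenoxide while the 5- and 7-phenoxides formed at once make the pyranone too electron-rich for ring-opening addition at C2, the water-rich excess of base prevents any methylating sulfonate ester from building up, and the cold mild acidification avoids chroman closure of the liberated ortho-prenylphenol.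

## Compound list

1 | methyl vanillate (methyl 4-hydroxy-3-methoxybenzoate) | COC(=O)c1ccc(O)c(OC)c1 | starting material
2 | 3-chloro-3-methylbut-1-yne | C#CC(C)(C)Cl | starting material
3 | methyl 3-methoxy-4-[(2-methylbut-3-yn-2-yl)oxy]benzoate | COC(=O)c1ccc(OC(C)(C)C#C)c(OC)c1 | intermediate
4 | methyl 3-methoxy-4-[(2-methylbut-3-en-2-yl)oxy]benzoate | COC(=O)c1ccc(OC(C)(C)C=C)c(OC)c1 | intermediate
5 | methyl 5-methoxy-3-(3-methylbut-2-en-1-yl)-4-oxocyclohexa-1,5-diene-1-carboxylate (racemic ortho-dienone, not isolated) | O=C1C(OC)=CC(C(=O)OC)=CC1CC=C(C)C | intermediate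
6 | methyl 4-hydroxy-3-methoxy-5-(3-methylbut-2-en-1-yl)benzoate | COC(=O)c1cc(CC=C(C)C)c(O)c(OC)c1 | intermediate
7 | methyl 3-methoxy-5-(3-methylbut-2-en-1-yl)-4-(tosyloxy)benzoate | COC(=O)c1cc(CC=C(C)C)c(OS(=O)(=O)c2ccc(C)cc2)c(OC)c1 | intermediate
8 | methyl methoxyacetate | COCC(=O)OC | starting material
9 | lithium enolate of methyl methoxyacetate (chelated, geometry without consequence, not isolated) | [Li+].[O-]C(OC)=COC | intermediate
10 | methyl 2-methoxy-3-[3-methoxy-5-(3-methylbut-2-en-1-yl)-4-(tosyloxy)phenyl]-3-oxopropanoate (racemic, enolisable) | COC(=O)C(OC)C(=O)c1cc(OC)c(OS(=O)(=O)c2ccc(C)cc2)c(CC=C(C)C)c1 | intermediate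
11 | phloroglucinol (benzene-1,3,5-triol) | Oc1cc(O)cc(O)c1 | starting material
12 | 2-methoxy-3-[3-methoxy-5-(3-methylbut-2-en-1-yl)-4-(tosyloxy)phenyl]-3-oxoprop-1-en-1-one (aroyl(methoxy)ketene, not isolated) | O=C=C(OC)C(=O)c1cc(OC)c(OS(=O)(=O)c2ccc(C)cc2)c(CC=C(C)C)c1 | intermediate
13 | 2-methoxy-1-[3-methoxy-5-(3-methylbut-2-en-1-yl)-4-(tosyloxy)phenyl]-3-(2,4,6-trihydroxyphenyl)propane-1,3-dione (racemic, not isolated) | O=C(c1c(O)cc(O)cc1O)C(OC)C(=O)c1cc(OC)c(OS(=O)(=O)c2ccc(C)cc2)c(CC=C(C)C)c1 | intermediate
14 | 2,5,7-trihydroxy-3-methoxy-2-[3-methoxy-5-(3-methylbut-2-en-1-yl)-4-(tosyloxy)phenyl]chroman-4-one (racemic diastereomer mixture, not isolated) | COC1C(=O)c2c(O)cc(O)cc2OC1(O)c1cc(OC)c(OS(=O)(=O)c2ccc(C)cc2)c(CC=C(C)C)c1 | intermediate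
15 | 4'-O-tosyl dodoviscin J, 4-(5,7-dihydroxy-3-methoxy-4-oxo-4H-chromen-2-yl)-2-methoxy-6-(3-methylbut-2-en-1-yl)phenyl 4-methylbenzenesulfonate | COc1cc(-c2oc3cc(O)cc(O)c3c(=O)c2OC)cc(CC=C(C)C)c1OS(=O)(=O)c1ccc(C)cc1 | intermediate
16 | dodoviscin J, 5,7-dihydroxy-2-[4-hydroxy-3-methoxy-5-(3-methylbut-2-en-1-yl)phenyl]-3-methoxy-4H-chromen-4-one | COc1cc(-c2oc3cc(O)cc(O)c3c(=O)c2OC)cc(CC=C(C)C)c1O | target

## Step count and risks

Total steps: 7. Longest linear sequence: 7 steps (1 → 3 → 4 → 6 → 7 → 10 → 15 → 16).

**Step 6.**
- What may go wrong: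
  - The water of condensation may hydrolyse the ketene, and decarboxylation would then consume the keto ester.
  - The α-methoxy group may slow C-acylation.
  - Long exposure near 240 °C may degrade the prenyl group or the sulfonate.
  - Some closure may take the coumarin course.
- Fallback: it sets out from 7 and 11 and comes back at 13, and from there at 15. It assembles the same diketone anionically at low temperature.
  - Saponification of 7 (LiOH, THF–H2O, rt) gives 3-methoxy-5-(3-methylbut-2-en-1-yl)-4-(tosyloxy)benzoic acid F1.
  - 1-Chloro-N,N,2-trimethylprop-1-en-1-amine (CH2Cl2, 0 °C, neutral) converts F1 into 3-methoxy-5-(3-methylbut-2-en-1-yl)-4-(tosyloxy)benzoyl chloride F2.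
  - In parallel, Hoesch acylation of 11 with methoxyacetonitrile (ZnCl2, dry HCl, Et2O, 0 °C) gives 2-methoxy-1-(2,4,6-trihydroxyphenyl)ethan-1-iminium chloride F3.
  - Hot water hydrolyses F3 to 2-methoxy-1-(2,4,6-trihydroxyphenyl)ethan-1-one F4.
  - F4 is fully deprotonated with LiN(SiMe3)2 (5 equiv, THF, −78 °C) and acylated at carbon by F2 (1 equiv), a known way to make flavone diketones from unprotected polyhydroxyacetophenones. This gives 13, now isolated.
  - Warming 13 in AcOH buffered with NaOAc closes it through 14 to 15.

**Step 5.**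
- What may go wrong:
  - The methoxyacetate may self-condense.
  - Addition to the aryl ester may be sluggish.
  - Retro-Claisen cleavage may occur.
  - The methoxide released may strip the sulfonate on warming.
- Fallback: it sets out from 7 and comes back at 10. It replaces the acyl substitution with an aldol addition followed by oxidation.
  - i-Bu2AlH (CH2Cl2, −78 to 0 °C) reduces 7 to 4-(hydroxymethyl)-2-methoxy-6-(3-methylbut-2-en-1-yl)phenyl 4-methylbenzenesulfonate F5.
  - MnO2 (CH2Cl2, rt) oxidises F5 to 4-formyl-2-methoxy-6-(3-methylbut-2-en-1-yl)phenyl 4-methylbenzenesulfonate F6.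
  - Enolate 9 adds to F6 at −78 °C to give methyl 3-hydroxy-2-methoxy-3-[3-methoxy-5-(3-methylbut-2-en-1-yl)-4-(tosyloxy)phenyl]propanoate F7 as a diastereomer mixture of no consequence.
  - Dess–Martin periodinane (CH2Cl2, NaHCO3) oxidises F7 to 10.

**Step 3.**
- What may go wrong:
  - The tertiary allyl ether may fragment to the phenol and isoprene.
  - The product may cyclise further to a chroman.
  - Over-hydrogenated material carried over from step 2 cannot rearrange.
- Fallback: it sets out from 1 and comes back at 7. It bypasses steps 1 to 4 by cross-coupling.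
  - Iodination of 1 ortho to the hydroxyl (NIS, cat. CF3CO2H, MeCN, rt) gives methyl 4-hydroxy-3-iodo-5-methoxybenzoate F8.
  - Tosylation (TsCl, K2CO3, acetone, reflux) gives methyl 3-iodo-5-methoxy-4-(tosyloxy)benzoate F9.
  - Stille coupling with tributyl(3-methylbut-2-en-1-yl)stannane (Pd(PPh3)4, DMF, 95 °C) replaces the iodide by the linear prenyl group to give 7. The aryl tosylate is inert under these conditions.

## Further compounds

F1 | step 6 | 3-methoxy-5-(3-methylbut-2-en-1-yl)-4-(tosyloxy)benzoic acid | OC(=O)c1cc(CC=C(C)C)c(OS(=O)(=O)c2ccc(C)cc2)c(OC)c1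
F2 | step 6 | 3-methoxy-5-(3-methylbut-2-en-1-yl)-4-(tosyloxy)benzoyl chloride | ClC(=O)c1cc(CC=C(C)C)c(OS(=O)(=O)c2ccc(C)cc2)c(OC)c1
F3 | step 6 | 2-methoxy-1-(2,4,6-trihydroxyphenyl)ethan-1-iminium chloride | COCC(=[NH2+])c1c(O)cc(O)cc1O.[Cl-]
F4 | step 6 | 2-methoxy-1-(2,4,6-trihydroxyphenyl)ethan-1-one | COCC(=O)c1c(O)cc(O)cc1O
F5 | step 5 | 4-(hydroxymethyl)-2-methoxy-6-(3-methylbut-2-en-1-yl)phenyl 4-methylbenzenesulfonate | OCc1cc(CC=C(C)C)c(OS(=O)(=O)c2ccc(C)cc2)c(OC)c1
F6 | step 5 | 4-formyl-2-methoxy-6-(3-methylbut-2-en-1-yl)phenyl 4-methylbenzenesulfonate | O=Cc1cc(CC=C(C)C)c(OS(=O)(=O)c2ccc(C)cc2)c(OC)c1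
F7 | step 5 | methyl 3-hydroxy-2-methoxy-3-[3-methoxy-5-(3-methylbut-2-en-1-yl)-4-(tosyloxy)phenyl]propanoate (racemic syn/anti mixture) | COC(=O)C(OC)C(O)c1cc(OC)c(OS(=O)(=O)c2ccc(C)cc2)c(CC=C(C)C)c1
F8 | step 3 | methyl 4-hydroxy-3-iodo-5-methoxybenzoate | COC(=O)c1cc(I)c(O)c(OC)c1
F9 | step 3 | methyl 3-iodo-5-methoxy-4-(tosyloxy)benzoate | COC(=O)c1cc(I)c(OS(=O)(=O)c2ccc(C)cc2)c(OC)c1
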